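**Retrosynthetic overview**

1. Target 22 comes from tetra-MOM ether 20 by acid-free acetal removal. The two prenyl groups of 20 are grown from the two CH2CH2OSi arms of 17 (desilylation, oxidation, double Wittig).
2. The strategy rests on ring B: its adjacent carbons C2′, C1′ and C6′ carry prenyl, benzofuran C2 and prenyl, between the oxygens on C3′ and C5′. This is an ortho/ipso/ortho pattern around one carbon, so C2′–CH2, C1′–C2 and C6′–CH2 are all made in one palladium/norbornene operation from iodide 15, two molecules of bromide 16 and boronate 13.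
3. Boronate 13 comes from benzofuran 11 by C2 lithiation–borylation. The (R) centre on the C7 side chain is set by copper-catalysed asymmetric SN2′ methylation of allylic bromide 10.
4. Ring order: both benzene rings are bought (2,4,6-trihydroxybenzaldehyde for ring A, 5-iodoresorcinol for ring B). The furan ring is the only ring made (step 4, alkyne cyclisation onto the phenol oxygen); the key step closes no ring.

Key step: step 11

Assumption: 5-iodoresorcinol and (2-bromoethoxy)(tert-butyl)dimethylsilane are purchased. Taniaphos is specified by the sense of induction it shows with (E)-cinnamyl bromide, both antipodes being available. Ring B is numbered with primes, C1′ on benzofuran C2.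

**Route**

Step 1
Reactants: 1 2,4,6-trihydroxybenzaldehyde
Product: 2 2-hydroxy-4,6-bis(methoxymethoxy)benzaldehyde
Conditions: MOMCl (2.2 equiv), i-Pr2NEt, CH2Cl2, 0 °C to rt
Reagents that add atoms: chloromethyl methyl ether, COCCl
Why: O-alkylation (MOM protection) takes the para hydroxyl and one ortho hydroxyl, while the remaining ortho hydroxyl is held in a hydrogen bond to the formyl group and should stay free with two equivalents of reagent.

Step 2
Reactants: 2 2-hydroxy-4,6-bis(methoxymethoxy)benzaldehyde
Product: 3 2-hydroxy-3-iodo-4,6-bis(methoxymethoxy)benzaldehyde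
Conditions: BnMe3N·ICl2 (1.0 equiv), NaHCO3, CH2Cl2–MeOH, rt
Reagents that add atoms: benzyltrimethylammonium dichloroiodate, C[N+](C)(C)Cc1ccccc1.Cl[I-]Cl
Why: Phenol-directed electrophilic aromatic iodination should attack C3, ortho to the free hydroxyl and para to the C6 ether, in preference to C5, which is buried between two MOM ethers, and the bicarbonate buffer protects the acetals.

Step 3
Reactants: 3 2-hydroxy-3-iodo-4,6-bis(methoxymethoxy)benzaldehyde
Product: 4 2-hydroxy-4,6-bis(methoxymethoxy)-3-[(trimethylsilyl)ethynyl]benzaldehyde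
Conditions: ethynyltrimethylsilane (1.5 equiv), PdCl2(PPh3)2 (5 mol %), CuI (10 mol %), Et3N, THF, 50 °C
Reagents that add atoms: ethynyltrimethylsilane, C#C[Si](C)(C)C
Why: Sonogashira coupling of an aryl iodide tolerates the free phenol and the aldehyde, and any material that already cyclises to the 2-silylbenzofuran converges on the same product in step 4.

Step 4
Reactants: 4 2-hydroxy-4,6-bis(methoxymethoxy)-3-[(trimethylsilyl)ethynyl]benzaldehyde
Product: 6 4,6-bis(methoxymethoxy)benzofuran-7-carbaldehyde, via ethynylphenol 5 (not isolated)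
Conditions: Bu4NF (2 equiv), THF, 65 °C
Reagents that add atoms: none
Why: Fluoride removes the alkyne silyl group and then, as base, promotes 5-endo-dig hydroalkoxylation of the ortho-ethynylphenol to close the furan ring, a 2-silylbenzofuran carried over from step 3 being protodesilylated under the same conditions.

Step 5
Reactants: 6 4,6-bis(methoxymethoxy)benzofuran-7-carbaldehyde
Product: 7 ethyl (E)-3-[4,6-bis(methoxymethoxy)benzofuran-7-yl]-2-methylprop-2-enoate
Conditions: Ph3P=C(CH3)CO2Et (1.5 equiv), toluene, 110 °C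
Reagents that add atoms: ethyl 2-(triphenylphosphoranylidene)propanoate, CCOC(=O)C(C)=P(c1ccccc1)(c1ccccc1)c1ccccc1
Why: Wittig olefination with a stabilised α-branched ylide should give the (E)-trisubstituted enoate, aryl trans to the ester, and heating overcomes the hindrance of the doubly ortho-oxygenated aldehyde.

Step 6
Reactants: 7 ethyl (E)-3-[4,6-bis(methoxymethoxy)benzofuran-7-yl]-2-methylprop-2-enoate
Product: 8 (E)-3-[4,6-bis(methoxymethoxy)benzofuran-7-yl]-2-methylprop-2-en-1-ol
Conditions: i-Bu2AlH (2.5 equiv), CH2Cl2, −78 °C; aqueous potassium sodium tartrate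
Reagents that add atoms: none
Why: 1,2-Reduction of the conjugated ester by the aluminium hydride gives the allylic alcohol without touching the alkene geometry, the benzofuran or the acetals.

Step 7
Reactants: 8 (E)-3-[4,6-bis(methoxymethoxy)benzofuran-7-yl]-2-methylprop-2-en-1-ol
Product: 10 7-[(E)-3-bromo-2-methylprop-1-en-1-yl]-4,6-bis(methoxymethoxy)benzofuran, via allylic mesylate 9 (not isolated)
Conditions: MsCl, Et3N, THF, −40 °C; then LiBr, 0 °C; used at once
Reagents that add atoms: lithium bromide, [Li+].[Br-]; methanesulfonyl chloride (atoms in intermediate 9 only), CS(=O)(=O)Cl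
Why: Mesylation followed by SN2 displacement with bromide works under non-acidic conditions that keep the MOM ethers and the (E)-alkene intact.

Step 8
Reactants: 10 7-[(E)-3-bromo-2-methylprop-1-en-1-yl]-4,6-bis(methoxymethoxy)benzofuran
Product: 11 4,6-bis(methoxymethoxy)-7-[(2R)-3-methylbut-3-en-2-yl]benzofuran
Conditions: MeMgBr (1.3 equiv), CuBr·SMe2 (5 mol %), Taniaphos (6 mol %, the antipode that gives (R)-3-arylbut-1-enes from (E)-cinnamyl bromides), CH2Cl2, −78 °C
Reagents that add atoms: methylmagnesium bromide, C[Mg]Br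
Why: In this copper-catalysed asymmetric allylic alkylation (SN2′) with a Grignard reagent, the chiral methylcopper–diphosphine complex adds anti to bromide at the aryl-bearing γ-carbon and reductive elimination from the σ-allyl complex of trivalent copper gives the branched alkene, the ligand choosing the alkene face and thus the (R) configuration, as established for (E)-cinnamyl and 2-methylcinnamyl halides.

Step 9
Reactants: 11 4,6-bis(methoxymethoxy)-7-[(2R)-3-methylbut-3-en-2-yl]benzofuran
Product: 13 2-{4,6-bis(methoxymethoxy)-7-[(2R)-3-methylbut-3-en-2-yl]benzofuran-2-yl}-4,4,5,5-tetramethyl-1,3,2-dioxaborolane, via 2-lithiobenzofuran 12 (not isolated)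
Conditions: n-BuLi (1.05 equiv), THF, −78 °C; then i-PrOBpin, −78 °C to rt
Reagents that add atoms: 2-isopropoxy-4,4,5,5-tetramethyl-1,3,2-dioxaborolane, CC(C)OB1OC(C)(C)C(C)(C)O1; n-butyllithium (lithium in intermediate 12 only), [Li]CCCC
Why: Deprotonation of the most acidic C–H bond (furan C2, α to oxygen) and electrophilic borylation of the aryllithium should be selective at −78 °C, where neither ortho-lithiation at C5 between the MOM ethers nor removal of the benzylic-allylic hydrogen of the stereocentre is expected to compete.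

Step 10
Reactants: 14 5-iodoresorcinol
Product: 15 1-iodo-3,5-bis(methoxymethoxy)benzene
Conditions: MOMCl (2.5 equiv), i-Pr2NEt, CH2Cl2, 0 °C to rt
Reagents that add atoms: chloromethyl methyl ether, COCCl
Why: O-alkylation (MOM protection) of both phenols proceeds while the aryl iodide is inert.

Step 11
Reactants: 15 1-iodo-3,5-bis(methoxymethoxy)benzene (1.5 equiv); 16 (2-bromoethoxy)(tert-butyl)dimethylsilane (5 equiv); 13 2-{4,6-bis(methoxymethoxy)-7-[(2R)-3-methylbut-3-en-2-yl]benzofuran-2-yl}-4,4,5,5-tetramethyl-1,3,2-dioxaborolane (1.0 equiv)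
Product: 17 2-{3,5-bis(methoxymethoxy)-2,6-bis[2-(tert-butyldimethylsilyloxy)ethyl]phenyl}-4,6-bis(methoxymethoxy)-7-[(2R)-3-methylbut-3-en-2-yl]benzofuran
Conditions: Pd(OAc)2 (10 mol %), P(2-furyl)3 (20 mol %), norbornene (2 equiv), Cs2CO3 (6 equiv), DMF–H2O 20:1, 70 °C; 13 added by syringe pump over 8 h
Reagents that add atoms: none
Why: This is a Catellani reaction (palladium/norbornene cooperative catalysis) with Suzuki–Miyaura termination: zerovalent palladium inserts into the C–I bond of 15, norbornene carbopalladation and carbonate-assisted ortho C–H palladation give a five-membered aryl–norbornyl palladacycle, and this takes up bromide 16 by oxidative addition to tetravalent palladium and reductively eliminates the aryl–CH2 bond, after which the sequence repeats at the second ortho position. Once both ortho carbons (future C2′ and C6′) carry an arm, steric compression expels norbornene by β-carbon elimination, and the 2,6-dialkylaryl complex of divalent palladium is transmetalated by boronate 13 and reductively eliminates the C1′–C2 bond. The closest known reaction type is the ortho,ortho-dialkylation of aryl iodides with primary alkyl bromides terminated by arylboronic acids; no ring is closed and no stereocentre is made, the (R) centre of 13 being a spectator remote from the metal. The step needs order selectivity (two alkylations before ipso coupling), which should follow from norbornene insertion into the unhindered arylpalladium iodide being much faster than transmetalation and is reinforced by adding 13 slowly as the limiting reagent; site selectivity is settled by the symmetry of 15, whose two ortho C–H bonds are equivalent while the C4 hydrogen between the ethers is out of reach of the palladacycle. Both ortho C–H bonds lie beside MOM ethers, which are small and acidify them toward carbonate-assisted metalation, but this flanking pattern and a 2-benzofuranyl boronate lie outside the examples on record, so the risk of the route sits here. A Heck reaction at the hindered 1,1-disubstituted isopropenyl alkene should be outrun by the excess of strained norbornene.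

Step 12
Reactants: 17 2-{3,5-bis(methoxymethoxy)-2,6-bis[2-(tert-butyldimethylsilyloxy)ethyl]phenyl}-4,6-bis(methoxymethoxy)-7-[(2R)-3-methylbut-3-en-2-yl]benzofuran
Product: 18 2,2′-{2-[4,6-bis(methoxymethoxy)-7-((2R)-3-methylbut-3-en-2-yl)benzofuran-2-yl]-4,6-bis(methoxymethoxy)-1,3-phenylene}diethanol
Conditions: Bu4NF (2.5 equiv), THF, 0 °C to rt
Reagents that add atoms: none
Why: Fluoride-mediated cleavage of the two primary silyl ethers leaves the MOM ethers, the alkene and the benzofuran untouched.

Step 13
Reactants: 18 2,2′-{2-[4,6-bis(methoxymethoxy)-7-((2R)-3-methylbut-3-en-2-yl)benzofuran-2-yl]-4,6-bis(methoxymethoxy)-1,3-phenylene}diethanol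
Product: 19 2,2′-{2-[4,6-bis(methoxymethoxy)-7-((2R)-3-methylbut-3-en-2-yl)benzofuran-2-yl]-4,6-bis(methoxymethoxy)-1,3-phenylene}diacetaldehyde
Conditions: Dess–Martin periodinane (3 equiv), NaHCO3, CH2Cl2, 0 °C to rt; crude product used at once
Reagents that add atoms: none
Why: Dess–Martin oxidation converts both primary alcohols into the arylacetaldehydes under buffered conditions that avoid over-oxidation and enolisation.

Step 14
Reactants: 19 2,2′-{2-[4,6-bis(methoxymethoxy)-7-((2R)-3-methylbut-3-en-2-yl)benzofuran-2-yl]-4,6-bis(methoxymethoxy)-1,3-phenylene}diacetaldehyde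
Product: 20 2-[3,5-bis(methoxymethoxy)-2,6-bis(3-methylbut-2-en-1-yl)phenyl]-4,6-bis(methoxymethoxy)-7-[(2R)-3-methylbut-3-en-2-yl]benzofuran
Conditions: i-PrPPh3I (6 equiv), n-BuLi (5.8 equiv), THF, 0 °C; then 19, −78 °C to rt
Reagents that add atoms: isopropyltriphenylphosphonium iodide, CC(C)[P+](c1ccccc1)(c1ccccc1)c1ccccc1.[I-]
Why: Double Wittig olefination with the non-stabilised isopropylidene ylide raises no E/Z question because the ylide terminus is symmetric, and low temperature with excess ylide should limit enolisation of the arylacetaldehydes.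

Step 15
Reactants: 20 2-[3,5-bis(methoxymethoxy)-2,6-bis(3-methylbut-2-en-1-yl)phenyl]-4,6-bis(methoxymethoxy)-7-[(2R)-3-methylbut-3-en-2-yl]benzofuran
Product: 22 2-[3,5-dihydroxy-2,6-bis(3-methylbut-2-en-1-yl)phenyl]-7-[(2R)-3-methylbut-3-en-2-yl]benzofuran-4,6-diol, via tetrakis(trimethylsilyl) ether 21 (not isolated)
Conditions: TMSOTf (10 equiv), 2,2′-bipyridyl (15 equiv), MeCN, 0 °C to rt; then H2O, rt
Reagents that add atoms: trimethylsilyl trifluoromethanesulfonate (silyl groups of intermediate 21 only), C[Si](C)(C)OS(=O)(=O)C(F)(F)F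
Why: Silyl triflate/2,2′-bipyridyl cleavage of aromatic MOM ethers converts each acetal into the aryl silyl ether with transfer of the methoxymethyl group to bipyridyl, and water then hydrolyses the silyl ethers, so no free Brønsted acid meets the ortho-prenyl phenols or the isopropenyl group, which could otherwise cyclise to chromans or a dihydrobenzofuran or isomerise and erase the stereocentre.

**Compound list**

1 | 2,4,6-trihydroxybenzaldehyde | O=Cc1c(O)cc(O)cc1O | starting material
2 | 2-hydroxy-4,6-bis(methoxymethoxy)benzaldehyde | O=Cc1c(O)cc(OCOC)cc1OCOC | intermediate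
3 | 2-hydroxy-3-iodo-4,6-bis(methoxymethoxy)benzaldehyde | O=Cc1c(O)c(I)c(OCOC)cc1OCOC | intermediate
4 | 2-hydroxy-4,6-bis(methoxymethoxy)-3-[(trimethylsilyl)ethynyl]benzaldehyde | O=Cc1c(O)c(C#C[Si](C)(C)C)c(OCOC)cc1OCOC | intermediate
5 | 3-ethynyl-2-hydroxy-4,6-bis(methoxymethoxy)benzaldehyde (not isolated) | O=Cc1c(O)c(C#C)c(OCOC)cc1OCOC | intermediate
6 | 4,6-bis(methoxymethoxy)benzofuran-7-carbaldehyde | O=Cc1c(OCOC)cc(OCOC)c2ccoc12 | intermediate
7 | ethyl (E)-3-[4,6-bis(methoxymethoxy)benzofuran-7-yl]-2-methylprop-2-enoate | CCOC(=O)/C(C)=C/c1c(OCOC)cc(OCOC)c2ccoc12 | intermediate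
8 | (E)-3-[4,6-bis(methoxymethoxy)benzofuran-7-yl]-2-methylprop-2-en-1-ol | OC/C(C)=C/c1c(OCOC)cc(OCOC)c2ccoc12 | intermediate
9 | (E)-3-[4,6-bis(methoxymethoxy)benzofuran-7-yl]-2-methylprop-2-en-1-yl methanesulfonate (not isolated) | CS(=O)(=O)OC/C(C)=C/c1c(OCOC)cc(OCOC)c2ccoc12 | intermediate
10 | 7-[(E)-3-bromo-2-methylprop-1-en-1-yl]-4,6-bis(methoxymethoxy)benzofuran | BrC/C(C)=C/c1c(OCOC)cc(OCOC)c2ccoc12 | intermediate
11 | 4,6-bis(methoxymethoxy)-7-[(2R)-3-methylbut-3-en-2-yl]benzofuran | C=C(C)[C@@H](C)c1c(OCOC)cc(OCOC)c2ccoc12 | intermediate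
12 | 2-lithio-4,6-bis(methoxymethoxy)-7-[(2R)-3-methylbut-3-en-2-yl]benzofuran (not isolated) | C=C(C)[C@@H](C)c1c(OCOC)cc(OCOC)c2cc([Li])oc12 | intermediate
13 | 2-{4,6-bis(methoxymethoxy)-7-[(2R)-3-methylbut-3-en-2-yl]benzofuran-2-yl}-4,4,5,5-tetramethyl-1,3,2-dioxaborolane | C=C(C)[C@@H](C)c1c(OCOC)cc(OCOC)c2cc(B3OC(C)(C)C(C)(C)O3)oc12 | intermediate
14 | 5-iodoresorcinol | Oc1cc(O)cc(I)c1 | starting material
15 | 1-iodo-3,5-bis(methoxymethoxy)benzene | COCOc1cc(I)cc(OCOC)c1 | intermediate
16 | (2-bromoethoxy)(tert-butyl)dimethylsilane | BrCCO[Si](C)(C)C(C)(C)C | starting material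
17 | 2-{3,5-bis(methoxymethoxy)-2,6-bis[2-(tert-butyldimethylsilyloxy)ethyl]phenyl}-4,6-bis(methoxymethoxy)-7-[(2R)-3-methylbut-3-en-2-yl]benzofuran | C=C(C)[C@@H](C)c1c(OCOC)cc(OCOC)c2cc(-c3c(CCO[Si](C)(C)C(C)(C)C)c(OCOC)cc(OCOC)c3CCO[Si](C)(C)C(C)(C)C)oc12 | intermediate
18 | 2,2′-{2-[4,6-bis(methoxymethoxy)-7-((2R)-3-methylbut-3-en-2-yl)benzofuran-2-yl]-4,6-bis(methoxymethoxy)-1,3-phenylene}diethanol | C=C(C)[C@@H](C)c1c(OCOC)cc(OCOC)c2cc(-c3c(CCO)c(OCOC)cc(OCOC)c3CCO)oc12 | intermediate
19 | 2,2′-{2-[4,6-bis(methoxymethoxy)-7-((2R)-3-methylbut-3-en-2-yl)benzofuran-2-yl]-4,6-bis(methoxymethoxy)-1,3-phenylene}diacetaldehyde | C=C(C)[C@@H](C)c1c(OCOC)cc(OCOC)c2cc(-c3c(CC=O)c(OCOC)cc(OCOC)c3CC=O)oc12 | intermediate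
20 | 2-[3,5-bis(methoxymethoxy)-2,6-bis(3-methylbut-2-en-1-yl)phenyl]-4,6-bis(methoxymethoxy)-7-[(2R)-3-methylbut-3-en-2-yl]benzofuran | C=C(C)[C@@H](C)c1c(OCOC)cc(OCOC)c2cc(-c3c(CC=C(C)C)c(OCOC)cc(OCOC)c3CC=C(C)C)oc12 | intermediate
21 | tetrakis(trimethylsilyl) ether of 22 (not isolated) | C=C(C)[C@@H](C)c1c(O[Si](C)(C)C)cc(O[Si](C)(C)C)c2cc(-c3c(CC=C(C)C)c(O[Si](C)(C)C)cc(O[Si](C)(C)C)c3CC=C(C)C)oc12 | intermediate
22 | 2-[3,5-dihydroxy-2,6-bis(3-methylbut-2-en-1-yl)phenyl]-7-[(2R)-3-methylbut-3-en-2-yl]benzofuran-4,6-diol | C=C(C)[C@@H](C)c1c(O)cc(O)c2cc(-c3c(CC=C(C)C)c(O)cc(O)c3CC=C(C)C)oc12 | target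

**Step count**

Total: 15 steps. Longest linear sequence: 14 steps (steps 1–9 and 11–15).

**Steps most likely to fail**

Step 11. The palladacycle may fail to form or to alkylate at ortho positions that sit beside a MOM ether, so the sequence could stall after no or one alkylation. Further dangers are ipso coupling of 13 before both ortho carbons are filled, norbornene-containing by-products, protodeboronation of the 2-benzofuranyl boronate, and palladium hydride migration of the isopropenyl double bond. The fallback builds the crowded edge of ring B by sigmatropic chemistry and leaves only one bond to cross-coupling. It sets out from 14: O-allylation (allyl bromide, K2CO3, acetone) should give 1,3-bis(allyloxy)-5-iodobenzene F1. Double aromatic Claisen rearrangement (N,N-diethylaniline, 190 °C) should give 4,6-diallyl-5-iodobenzene-1,3-diol F2, each allyl group moving to the carbon para to the other oxygen and next to iodine, with any isomer bearing an allyl between the oxygens removed by chromatography. MOM protection (MOMCl, i-Pr2NEt) should give 2-iodo-4,6-bis(methoxymethoxy)-1,3-di(prop-2-en-1-yl)benzene F3. Cross-metathesis with 2-methylbut-2-ene and the second-generation Grubbs catalyst should give 2-iodo-4,6-bis(methoxymethoxy)-1,3-bis(3-methylbut-2-en-1-yl)benzene F4. Suzuki–Miyaura coupling of F4 with 13 (Pd(OAc)2, SPhos, K3PO4, toluene–H2O, 80 °C) comes back to the route at 20, so steps 12–14 fall away.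

Step 8. Methyl transfer may go to the unhindered α-carbon (linear product) because the γ-carbon carries a doubly ortho-substituted aryl group and a neighbouring methyl. Enantioselectivity may be eroded by chelation of magnesium or copper to the ortho MOM ether, or by ionisation of the electron-rich allylic bromide. The fallback sets the centre by a stereospecific 1,2-metallate shift and sets out from 6. Methylenation (Ph3PCH3Br, KOt-Bu, THF) should give 4,6-bis(methoxymethoxy)-7-vinylbenzofuran F5. Copper hydride-catalysed Markovnikov hydroboration (CuCl, NaOt-Bu, the DTBM-SEGPHOS antipode leading to the (S) product, HBpin, toluene) should give 2-{(1S)-1-[4,6-bis(methoxymethoxy)benzofuran-7-yl]ethyl}-4,4,5,5-tetramethyl-1,3,2-dioxaborolane F6. Zweifel olefination (isopropenyllithium, THF, −78 °C; I2, MeOH; NaOMe) transfers the benzylic carbon with retention and comes back to the route at 11.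

Step 14. The basic ylide may enolise the arylacetaldehydes, leading to aldol self-condensation or an incomplete second olefination, and dialdehyde 19 may degrade before it reacts. The fallback reverses the polarity so that no arylacetaldehyde is needed, and sets out from 18. Appel iodination (I2, PPh3, imidazole, CH2Cl2) should give 2-[2,6-bis(2-iodoethyl)-3,5-bis(methoxymethoxy)phenyl]-4,6-bis(methoxymethoxy)-7-[(2R)-3-methylbut-3-en-2-yl]benzofuran F7. Heating with PPh3 (MeCN, 80 °C) should give the bis(triphenylphosphonium) diiodide F8. Ylide formation (n-BuLi, THF, −78 °C) and Wittig reaction with acetone come back to the route at 20.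

**Further compounds**

F1 | step 11 | 1,3-bis(allyloxy)-5-iodobenzene | C=CCOc1cc(I)cc(OCC=C)c1
F2 | step 11 | 4,6-diallyl-5-iodobenzene-1,3-diol | C=CCc1c(O)cc(O)c(CC=C)c1I
F3 | step 11 | 2-iodo-4,6-bis(methoxymethoxy)-1,3-di(prop-2-en-1-yl)benzene | C=CCc1c(OCOC)cc(OCOC)c(CC=C)c1I
F4 | step 11 | 2-iodo-4,6-bis(methoxymethoxy)-1,3-bis(3-methylbut-2-en-1-yl)benzene | CC(C)=CCc1c(OCOC)cc(OCOC)c(CC=C(C)C)c1I
F5 | step 8 | 4,6-bis(methoxymethoxy)-7-vinylbenzofuran | C=Cc1c(OCOC)cc(OCOC)c2ccoc12
F6 | step 8 | 2-{(1S)-1-[4,6-bis(methoxymethoxy)benzofuran-7-yl]ethyl}-4,4,5,5-tetramethyl-1,3,2-dioxaborolane | CC1(C)OB(OC1(C)C)[C@@H](C)c1c(OCOC)cc(OCOC)c2ccoc12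
F7 | step 14 | 2-[2,6-bis(2-iodoethyl)-3,5-bis(methoxymethoxy)phenyl]-4,6-bis(methoxymethoxy)-7-[(2R)-3-methylbut-3-en-2-yl]benzofuran | C=C(C)[C@@H](C)c1c(OCOC)cc(OCOC)c2cc(-c3c(CCI)c(OCOC)cc(OCOC)c3CCI)oc12
F8 | step 14 | {2-[4,6-bis(methoxymethoxy)-7-((2R)-3-methylbut-3-en-2-yl)benzofuran-2-yl]-4,6-bis(methoxymethoxy)-1,3-phenylene}bis(ethane-2,1-diyl)bis(triphenylphosphonium) diiodide | C=C(C)[C@@H](C)c1c(OCOC)cc(OCOC)c2cc(-c3c(CC[P+](c4ccccc4)(c4ccccc4)c4ccccc4)c(OCOC)cc(OCOC)c3CC[P+](c4ccccc4)(c4ccccc4)c4ccccc4)oc12.[I-].[I-]
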